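A direct plan would join three benzylated gallic acid units by two acylations of phenols and finish by hydrogenolysis.
Ring B would enter as 3,5-bis(benzyloxy)-4-hydroxybenzaldehyde A1, to be won by cleaving the para benzyl ether out of the three of its tribenzyl ether; acylation with a protected galloyl chloride and oxidation of the formyl group would give the two-ring acid A2.
The chloride of A2 would then have to acylate one meta hydroxyl of a gallate ester whose three phenols are free, to give the hexabenzyl compound A3.
Its weakest steps would be: (a) this mono-acylation of a free pyrogallol with precious A2. The para hydroxyl is the most acidic, acyl groups shift between neighbouring phenolic oxygens, and no established method fixes the site, so meta/para and mono/di mixtures would be expected late in the route.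
(b) The removal of one benzyl ether out of three to reach A1, which would rest on a small electronic bias and could over-cleave.
(c) The aldehyde detour for the ring B carboxyl, which would spend an oxidation step without any gain in complexity.

Plan of the new route
Ring A of the target is a benzoic acid with oxygens on C3, C4 and C5, that is, the carbon skeleton and all five oxygens of (−)-shikimic acid, from which it differs by four hydrogens only. Its acylated meta oxygen corresponds to O5 of shikimic acid, the one hydroxyl left free by the 3,4-acetonide.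
The retrosynthesis therefore first takes ring A back to the cyclohex-1-ene-3,4-diol 12, then cuts the C5–O ester bond on sp3 carbon to acetonide 10 and the two-ring acid 7, and last the para ester of ring B.
Rings C and B are aromatic from the start. Ring A arises last, in the key step, by oxidation of the diol and tautomerization, as in the biosynthesis of gallate from 3-dehydroshikimate.
No free pyrogallol is acylated, because the ester sits on O5 before the phenols exist. No benzyl ether is cleaved selectively, because the para oxygen of ring B is marked at the outset by allylation of the most acidic phenol of gallic acid. The ring B carboxyl never leaves the acid oxidation level.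

Key step: step 9

Remark: the target has no stereocentre, and the three stereocentres of shikimic acid are consumed in step 9. Because depside esters shift between neighbouring phenolic oxygens under base, the work-up of step 9 and all of step 10 are kept acidic or neutral.

Step 1
Reactants: 1 gallic acid
Product: 2 allyl 4-(allyloxy)-3,5-dihydroxybenzoate
Conditions: allyl bromide (2.1 equiv), KHCO3 (2.5 equiv), DMF, rt → 45 °C
Reagents that add atoms: allyl bromide, C=CCBr
Why: SN2 O-alkylation under acidity control: hydrogencarbonate ionizes only the carboxylic acid and then the 4-hydroxyl (para to the carbonyl and flanked by two hydrogen-bond donors, hence by far the most acidic phenol, the usual site of mono-alkylation of gallates), so the para oxygen of ring B is marked without any later selective deprotection.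

Step 2
Reactants: 2 allyl 4-(allyloxy)-3,5-dihydroxybenzoate
Product: 3 allyl 4-(allyloxy)-3,5-bis(benzyloxy)benzoate
Conditions: BnBr (2.4 equiv), K2CO3 (3 equiv), DMF, 50 °C
Reagents that add atoms: benzyl bromide, BrCc1ccccc1
Why: Williamson etherification of the two remaining phenols, with the allyl ester and allyl ether inert to carbonate.

Step 3
Reactants: 3 allyl 4-(allyloxy)-3,5-bis(benzyloxy)benzoate
Product: 4 3,5-bis(benzyloxy)-4-hydroxybenzoic acid
Conditions: Pd(PPh3)4 (5 mol %), morpholine (6 equiv), THF, rt → 40 °C; 1 M HCl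
Reagents that add atoms: none
Why: Tsuji–Trost deallylation: zerovalent palladium ionizes both the allyl ester and the allyl aryl ether (carboxylate and the electron-poor phenoxide are good leaving groups) to π-allylpalladium species that morpholine traps, while the benzyl ethers are untouched.

Step 4
Reactants: 4 3,5-bis(benzyloxy)-4-hydroxybenzoic acid; 5 3,4,5-tris(benzyloxy)benzoic acid
Product: 7 3,5-bis(benzyloxy)-4-{[3,4,5-tris(benzyloxy)benzoyl]oxy}benzoic acid, via acid chloride 6 (not isolated)
Conditions: a) 5, (COCl)2 (1.3 equiv), DMF (cat.), CH2Cl2, 0 °C → rt, evaporate; b) 4, NaOH (2.2 equiv), H2O/THF (1:1), 0 °C, add 6 (1.2 equiv) in THF, 1 h; c) 1 M HCl to pH 2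
Reagents that add atoms: none
Why: Schotten–Baumann O-aroylation of a hydroxybenzoic acid dianion (as with 4-hydroxybenzoic or syringic acid): in aqueous base the phenoxide is the better acyl acceptor than the solvated carboxylate, any mixed anhydride is hydrolysed back, only one phenol is present so no question of site arises, and the new aryl ester, flanked by two benzyloxy groups, should withstand cold dilute hydroxide.

Step 5
Reactants: 8 (−)-shikimic acid
Product: 9 4-methoxybenzyl shikimate [4-methoxybenzyl (3R,4S,5R)-3,4,5-trihydroxycyclohex-1-ene-1-carboxylate]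
Conditions: 4-methoxybenzyl chloride (1.1 equiv), KHCO3 (1.2 equiv), NaI (0.1 equiv), DMF, rt → 40 °C
Reagents that add atoms: 4-methoxybenzyl chloride, COc1ccc(CCl)cc1
Why: SN2 alkylation of the carboxylate only (the secondary alcohols are not ionized by hydrogencarbonate), leaving the stereocentres untouched and giving an ester that falls together with the benzyl ethers in the last step.

Step 6
Reactants: 9 4-methoxybenzyl shikimate
Product: 10 4-methoxybenzyl 3,4-O-isopropylideneshikimate (3R,4S,5R; 5-hydroxyl free)
Conditions: 2,2-dimethoxypropane (3 equiv), CSA (5 mol %), acetone, rt; Et3N quench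
Reagents that add atoms: 2,2-dimethoxypropane, COC(C)(C)OC
Why: Acid-catalysed transketalization in which only the cis 3,4-diol can close a dioxolane (O4 and O5 are trans), the standard way to single out O5 of shikimate esters.

Step 7
Reactants: 7 3,5-bis(benzyloxy)-4-{[3,4,5-tris(benzyloxy)benzoyl]oxy}benzoic acid; 10 4-methoxybenzyl 3,4-O-isopropylideneshikimate
Product: 11 4-methoxybenzyl 5-O-[3,5-bis(benzyloxy)-4-{[3,4,5-tris(benzyloxy)benzoyl]oxy}benzoyl]-3,4-O-isopropylideneshikimate
Conditions: 7 (1.1 equiv), EDC·HCl (1.5 equiv), DMAP (0.5 equiv), CH2Cl2, 0 °C → rt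
Reagents that add atoms: none
Why: Steglich esterification of the only free hydroxyl, a secondary alcohol on sp3 carbon, so the future meta ester is placed without any competition among phenols; the C5–O bond is not broken, so the configuration is retained (and is irrelevant later).

Step 8
Reactants: 11 4-methoxybenzyl 5-O-[3,5-bis(benzyloxy)-4-{[3,4,5-tris(benzyloxy)benzoyl]oxy}benzoyl]-3,4-O-isopropylideneshikimate
Product: 12 4-methoxybenzyl 5-O-[3,5-bis(benzyloxy)-4-{[3,4,5-tris(benzyloxy)benzoyl]oxy}benzoyl]shikimate (3,4-diol free, shikimate configuration retained)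
Conditions: AcOH/H2O (4:1), 45 °C; co-evaporation with toluene
Reagents that add atoms: none
Why: Mild acid hydrolysis of the isopropylidene ketal, which spares the benzyl ethers, both aryl esters and the 4-methoxybenzyl ester and, being acidic, gives the aroyl group on O5 little chance to shift to O4.

Step 9
Reactants: 12 4-methoxybenzyl 5-O-[3,5-bis(benzyloxy)-4-{[3,4,5-tris(benzyloxy)benzoyl]oxy}benzoyl]shikimate
Product: 14 4-methoxybenzyl 3-{[3,5-bis(benzyloxy)-4-{[3,4,5-tris(benzyloxy)benzoyl]oxy}benzoyl]oxy}-4,5-dihydroxybenzoate, via diketone 13 (not isolated)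
Conditions: DMSO (5 equiv), (CF3CO)2O (2.6 equiv), CH2Cl2, −78 °C, then 12, 1 h; Et3N (8 equiv), −78 → −20 °C; AcOH (10 equiv), −20 °C; aq. NaH2PO4, under argon
Reagents that add atoms: none
Why: Both hydroxyls are first converted at −78 °C into alkoxysulfonium ions, and the amine then triggers two ylide fragmentations (Swern-type activated-DMSO oxidation in the trifluoroacetic anhydride variant used for vicinal diols) to the 3,4-diketone 13, whose C5–H and C6–H2 are removed by the same base so that two enolizations deliver the benzene ring. The closest known reaction types are the activated-DMSO oxidation of cyclic cis-1,2-diols to 1,2-diketones with in situ enolization to tropolones or catechols, and the dehydrogenation of 3-dehydroshikimate to gallate in biosynthesis. No ring is closed: the six-membered carbocycle of shikimic acid is kept and only brought to the aromatic oxidation level, which makes ring A the last ring of the target to arise. No stereocentre is formed, and the three of shikimic acid are erased. The selectivity needed is oxidation at C3 and C4 without loss of the C5 aroyloxy group by beta-elimination; it should be secured by activating both hydroxyls before any base is added, so that a carbanion at C4 expels dimethyl sulfide from its own oxygen to give the carbonyl, while deprotonation at C5 gives an enol ester whose aroyloxy group sits on sp2 carbon and can no longer leave. The site of the ester is not a matter of phenol selectivity at all, since O5 was the only free hydroxyl of 10, and the cold acetic acid quench should keep the new 4-phenoxide from shifting the acyl group.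

Step 10
Reactants: 14 4-methoxybenzyl 3-{[3,5-bis(benzyloxy)-4-{[3,4,5-tris(benzyloxy)benzoyl]oxy}benzoyl]oxy}-4,5-dihydroxybenzoate
Product: 15 3-{[3,5-dihydroxy-4-{[3,4,5-trihydroxybenzoyl]oxy}benzoyl]oxy}-4,5-dihydroxybenzoic acid (CNP0317472.0)
Conditions: H2 (1 atm), 10% Pd/C, THF, rt; filter (Celite), evaporate below 30 °C; C18, H2O/MeCN (0.1% HCO2H)
Reagents that add atoms: none
Why: Catalytic hydrogenolysis removes the five benzyl ethers and the 4-methoxybenzyl ester under neutral conditions that leave both depside bonds in place and offer no base for acyl shifts; no stereocentre is present.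

Compound list
1 | gallic acid (3,4,5-trihydroxybenzoic acid) | OC(=O)c1cc(O)c(O)c(O)c1 | starting material
2 | allyl 4-(allyloxy)-3,5-dihydroxybenzoate | C=CCOC(=O)c1cc(O)c(OCC=C)c(O)c1 | intermediate
3 | allyl 4-(allyloxy)-3,5-bis(benzyloxy)benzoate | C=CCOC(=O)c1cc(OCc2ccccc2)c(OCC=C)c(OCc2ccccc2)c1 | intermediate
4 | 3,5-bis(benzyloxy)-4-hydroxybenzoic acid | OC(=O)c1cc(OCc2ccccc2)c(O)c(OCc2ccccc2)c1 | intermediate
5 | 3,4,5-tris(benzyloxy)benzoic acid | OC(=O)c1cc(OCc2ccccc2)c(OCc2ccccc2)c(OCc2ccccc2)c1 | starting material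
6 | 3,4,5-tris(benzyloxy)benzoyl chloride | ClC(=O)c1cc(OCc2ccccc2)c(OCc2ccccc2)c(OCc2ccccc2)c1 | intermediate
7 | 3,5-bis(benzyloxy)-4-{[3,4,5-tris(benzyloxy)benzoyl]oxy}benzoic acid | OC(=O)c1cc(OCc2ccccc2)c(OC(=O)c2cc(OCc3ccccc3)c(OCc3ccccc3)c(OCc3ccccc3)c2)c(OCc2ccccc2)c1 | intermediate
8 | (−)-shikimic acid [(3R,4S,5R)-3,4,5-trihydroxycyclohex-1-ene-1-carboxylic acid] | C1[C@H]([C@@H]([C@@H](C=C1C(=O)O)O)O)O | starting material
9 | 4-methoxybenzyl shikimate [4-methoxybenzyl (3R,4S,5R)-3,4,5-trihydroxycyclohex-1-ene-1-carboxylate] | C1[C@H]([C@@H]([C@@H](C=C1C(=O)OCc1ccc(OC)cc1)O)O)O | intermediate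
10 | 4-methoxybenzyl 3,4-O-isopropylideneshikimate (3R,4S,5R; 5-hydroxyl free) | C1[C@H]([C@@H]([C@@H](C=C1C(=O)OCc1ccc(OC)cc1)O2)OC2(C)C)O | intermediate
11 | 4-methoxybenzyl 5-O-[3,5-bis(benzyloxy)-4-{[3,4,5-tris(benzyloxy)benzoyl]oxy}benzoyl]-3,4-O-isopropylideneshikimate | C1[C@H]([C@@H]([C@@H](C=C1C(=O)OCc1ccc(OC)cc1)O2)OC2(C)C)OC(=O)c1cc(OCc2ccccc2)c(OC(=O)c2cc(OCc3ccccc3)c(OCc3ccccc3)c(OCc3ccccc3)c2)c(OCc2ccccc2)c1 | intermediate
12 | 4-methoxybenzyl 5-O-[3,5-bis(benzyloxy)-4-{[3,4,5-tris(benzyloxy)benzoyl]oxy}benzoyl]shikimate (3,4-diol free) | C1[C@H]([C@@H]([C@@H](C=C1C(=O)OCc1ccc(OC)cc1)O)O)OC(=O)c1cc(OCc2ccccc2)c(OC(=O)c2cc(OCc3ccccc3)c(OCc3ccccc3)c(OCc3ccccc3)c2)c(OCc2ccccc2)c1 | intermediate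
13 | 4-methoxybenzyl (5R)-5-{[3,5-bis(benzyloxy)-4-{[3,4,5-tris(benzyloxy)benzoyl]oxy}benzoyl]oxy}-3,4-dioxocyclohex-1-ene-1-carboxylate | C1[C@H](C(=O)C(=O)C=C1C(=O)OCc1ccc(OC)cc1)OC(=O)c1cc(OCc2ccccc2)c(OC(=O)c2cc(OCc3ccccc3)c(OCc3ccccc3)c(OCc3ccccc3)c2)c(OCc2ccccc2)c1 | intermediate
14 | 4-methoxybenzyl 3-{[3,5-bis(benzyloxy)-4-{[3,4,5-tris(benzyloxy)benzoyl]oxy}benzoyl]oxy}-4,5-dihydroxybenzoate | COc1ccc(COC(=O)c2cc(O)c(O)c(OC(=O)c3cc(OCc4ccccc4)c(OC(=O)c4cc(OCc5ccccc5)c(OCc5ccccc5)c(OCc5ccccc5)c4)c(OCc4ccccc4)c3)c2)cc1 | intermediate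
15 | 3-{[3,5-dihydroxy-4-{[3,4,5-trihydroxybenzoyl]oxy}benzoyl]oxy}-4,5-dihydroxybenzoic acid (CNP0317472.0) | O=C(O)c1cc(O)c(O)c(OC(=O)c2cc(O)c(OC(=O)c3cc(O)c(O)c(O)c3)c(O)c2)c1 | target

Total step count: 10. Longest linear sequence: 8 steps (steps 1, 2, 3, 4, 7, 8, 9, 10).

Steps most likely to fail

Step 9 (oxidation and aromatization). What may go wrong: the aroyloxy group may be lost from C5 by beta-elimination as soon as the first carbonyl is formed, which would leave a protocatechuate in place of the gallate ring. The aroyl group may also shift to the neighbouring para oxygen of the new pyrogallol before the acid quench. The fallback uses known chemistry, sets out from 1 and 7 and comes back to the route at 15. Gallic acid 1 would be alkylated at the carboxylate (BnBr, KHCO3, DMF) to benzyl gallate F1. Two vicinal hydroxyls of it would be tied up with dichlorodiphenylmethane (K2CO3, MeCN) as benzyl 7-hydroxy-2,2-diphenyl-1,3-benzodioxole-5-carboxylate F2. Since every vicinal pair contains the para oxygen, exactly one meta hydroxyl stays free, and it would be esterified with acid 7 (EDC·HCl, DMAP, CH2Cl2) to benzyl 7-{[3,5-bis(benzyloxy)-4-{[3,4,5-tris(benzyloxy)benzoyl]oxy}benzoyl]oxy}-2,2-diphenyl-1,3-benzodioxole-5-carboxylate F3. Hydrogenolysis (H2, 10% Pd/C, THF) would remove the ketal, the benzyl ester and the five benzyl ethers and give 15.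

Step 8 (ketal hydrolysis). What may go wrong: acid may promote a shift of the aroyl group from O5 to the freed O4, which would place the ester para after step 9, or the 4-methoxybenzyl ester may be solvolysed. The fallback sets out from 9 and 7 and comes back at 12. Triol 9 would be condensed with PhB(OH)2 (toluene, azeotropic removal of water) to 4-methoxybenzyl shikimate 3,4-O-phenylboronate F4, in which only the cis diol is bridged. The free 5-hydroxyl would be esterified with 7 (EDC·HCl, DMAP, CH2Cl2) to 4-methoxybenzyl 5-O-[3,5-bis(benzyloxy)-4-{[3,4,5-tris(benzyloxy)benzoyl]oxy}benzoyl]shikimate 3,4-O-phenylboronate F5. Boron would then be taken off by exchange with pinacol in CH2Cl2 at rt, without acid or base, to give 12.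

Step 4 (aroylation of the hydroxy acid). What may go wrong: acylation may occur at the carboxylate, the mixed anhydride then passing a ring B acyl group to another phenoxide and building oligomers, and chloride 6 may hydrolyse before it meets the hindered phenoxide. The fallback sets out from 3 and comes back at 11; the two ester bonds are made in the other order, so that the phenol is acylated when no carboxylic acid is present. The allyl ester of 3 would be saponified (LiOH, THF/H2O) to 4-(allyloxy)-3,5-bis(benzyloxy)benzoic acid F6. This would be esterified with alcohol 10 (EDC·HCl, DMAP, CH2Cl2) to 4-methoxybenzyl 5-O-[4-(allyloxy)-3,5-bis(benzyloxy)benzoyl]-3,4-O-isopropylideneshikimate F7. The allyl aryl ether would be cleaved with Pd(PPh3)4 and morpholine in THF to 4-methoxybenzyl 5-O-[3,5-bis(benzyloxy)-4-hydroxybenzoyl]-3,4-O-isopropylideneshikimate F8, and the phenol would be acylated with chloride 6 (Et3N, DMAP, CH2Cl2) to give 11.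

Further compounds
F1 | step 9 | benzyl gallate (benzyl 3,4,5-trihydroxybenzoate) | O=C(OCc1ccccc1)c1cc(O)c(O)c(O)c1
F2 | step 9 | benzyl 7-hydroxy-2,2-diphenyl-1,3-benzodioxole-5-carboxylate | O=C(OCc1ccccc1)c1cc(O)c2OC(c3ccccc3)(c3ccccc3)Oc2c1
F3 | step 9 | benzyl 7-{[3,5-bis(benzyloxy)-4-{[3,4,5-tris(benzyloxy)benzoyl]oxy}benzoyl]oxy}-2,2-diphenyl-1,3-benzodioxole-5-carboxylate | O=C(OCc1ccccc1)c1cc(OC(=O)c2cc(OCc3ccccc3)c(OC(=O)c3cc(OCc4ccccc4)c(OCc4ccccc4)c(OCc4ccccc4)c3)c(OCc3ccccc3)c2)c2OC(c3ccccc3)(c3ccccc3)Oc2c1
F4 | step 8 | 4-methoxybenzyl shikimate 3,4-O-phenylboronate (5-hydroxyl free) | C1[C@H]([C@@H]([C@@H](C=C1C(=O)OCc1ccc(OC)cc1)O2)OB2c1ccccc1)O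
F5 | step 8 | 4-methoxybenzyl 5-O-[3,5-bis(benzyloxy)-4-{[3,4,5-tris(benzyloxy)benzoyl]oxy}benzoyl]shikimate 3,4-O-phenylboronate | C1[C@H]([C@@H]([C@@H](C=C1C(=O)OCc1ccc(OC)cc1)O2)OB2c1ccccc1)OC(=O)c1cc(OCc2ccccc2)c(OC(=O)c2cc(OCc3ccccc3)c(OCc3ccccc3)c(OCc3ccccc3)c2)c(OCc2ccccc2)c1
F6 | step 4 | 4-(allyloxy)-3,5-bis(benzyloxy)benzoic acid | OC(=O)c1cc(OCc2ccccc2)c(OCC=C)c(OCc2ccccc2)c1
F7 | step 4 | 4-methoxybenzyl 5-O-[4-(allyloxy)-3,5-bis(benzyloxy)benzoyl]-3,4-O-isopropylideneshikimate | C1[C@H]([C@@H]([C@@H](C=C1C(=O)OCc1ccc(OC)cc1)O2)OC2(C)C)OC(=O)c1cc(OCc2ccccc2)c(OCC=C)c(OCc2ccccc2)c1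
F8 | step 4 | 4-methoxybenzyl 5-O-[3,5-bis(benzyloxy)-4-hydroxybenzoyl]-3,4-O-isopropylideneshikimate | C1[C@H]([C@@H]([C@@H](C=C1C(=O)OCc1ccc(OC)cc1)O2)OC2(C)C)OC(=O)c1cc(OCc2ccccc2)c(O)c(OCc2ccccc2)c1
A1 | direct plan | 3,5-bis(benzyloxy)-4-hydroxybenzaldehyde | O=Cc1cc(OCc2ccccc2)c(O)c(OCc2ccccc2)c1
A2 | direct plan | 3,5-bis(benzyloxy)-4-{[3,4,5-tris(benzyloxy)benzoyl]oxy}benzoic acid | OC(=O)c1cc(OCc2ccccc2)c(OC(=O)c2cc(OCc3ccccc3)c(OCc3ccccc3)c(OCc3ccccc3)c2)c(OCc2ccccc2)c1
A3 | direct plan | benzyl 3-{[3,5-bis(benzyloxy)-4-{[3,4,5-tris(benzyloxy)benzoyl]oxy}benzoyl]oxy}-4,5-dihydroxybenzoate | O=C(OCc1ccccc1)c1cc(O)c(O)c(OC(=O)c2cc(OCc3ccccc3)c(OC(=O)c3cc(OCc4ccccc4)c(OCc4ccccc4)c(OCc4ccccc4)c3)c(OCc3ccccc3)c2)c1
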